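Cuts, in retrosynthetic order: N–Cbz and the O–CH3 at C4'; C1'–C8a' (naphthalene ring); the Sonogashira bonds C2'–C3', C5–C1' and C4'–C4a'; C1–C8a (Pictet–Spengler); C4–C4a (aziridine opening).
Feature used: ring C1'–C2'–C3'–C4'–C4a'–C8a' carries the isoquinoline at C1' para to oxygen at C4'. In ring C4a'–C5'–C6'–C7'–C8'–C8a', C5' is blocked by methoxy, so C8a' is the only free carbon ortho to C4a' and an aryl enyne C8a'(H)–C4a'–C4'(O)=C3'–C2'≡C1' can close in one way only.
Forward order: nitrogen ring (step 4), C5 iodide and C5 alkyne, union with the anisole half as an (E)-β-iodoenol acetate (step 9), closure of the second naphthalene ring (step 10), O-methylation, N-deprotection.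
Stereochemistry: C3 (S) is the stereocentre of L-alaninol and no bond to it is ever broken. The alkene geometry (aryl cis to alkynyl) comes from an anti iodoacetoxylation.
The enol oxygen is carried as acetate rather than as methyl ether: this enol derivative is available with defined geometry, tolerates traces of acid, and pushes less electron density toward C1'.
Key step: step 10

Locants: unprimed = isoquinoline; primed = naphthalene, with C1' bearing the isoquinoline, C4' and C5' the oxygens and C7' the methyl group.
Assumption: the structure fixes only C3. The hindered C5–C1' axis is undefined, so step 10 may give both axial rotamers, and either or both count as the target.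

Step 1
Reactants: 1 L-alaninol
Product: 2 benzyl (S)-(1-hydroxypropan-2-yl)carbamate
Conditions: CbzCl, NaHCO3, THF–H2O, 0 °C to rt
Reagents that add atoms: benzyl chloroformate, O=C(Cl)OCc1ccccc1
Why: Schotten–Baumann N-acylation, in which the amine reacts far faster than the primary alcohol and the stereocentre is not involved.

Step 2
Reactants: 2 benzyl (S)-(1-hydroxypropan-2-yl)carbamate
Product: 4 benzyl (S)-2-methylaziridine-1-carboxylate, via O-tosylate 3 (not isolated)
Conditions: TsCl, powdered KOH, Et2O, reflux
Reagents that add atoms: 4-toluenesulfonyl chloride, Cc1ccc(cc1)S(=O)(=O)Cl (its atoms stay only in 3)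
Why: O-sulfonylation followed by 3-exo-tet displacement by the carbamate anion (Wenker-type aziridine synthesis) breaks only the CH2–O bond, so the methyl-bearing carbon stays S.

Step 3
Reactants: 5 1-bromo-3,5-dimethoxybenzene; 4 benzyl (S)-2-methylaziridine-1-carboxylate
Product: 7 benzyl (S)-[1-(3,5-dimethoxyphenyl)propan-2-yl]carbamate, via Grignard reagent 6 (not isolated)
Conditions: 5, Mg, THF, reflux; then CuBr·SMe2 (10 mol %), 4, THF, −30 °C to rt; aq. NH4Cl
Reagents that add atoms: magnesium, [Mg] (stays only in 6)
Why: Copper-catalysed SN2 opening of a carbamate-activated aziridine by an aryl Grignard reagent takes place at the unsubstituted ring carbon, forming C4–C4a and leaving the C–N stereocentre untouched.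

Step 4
Reactants: 7 benzyl (S)-[1-(3,5-dimethoxyphenyl)propan-2-yl]carbamate
Product: 8 benzyl (S)-6,8-dimethoxy-3-methyl-3,4-dihydroisoquinoline-2(1H)-carboxylate
Conditions: (CH2O)n, TFA, CH2Cl2, 0 °C to rt
Reagents that add atoms: paraformaldehyde (as formaldehyde), C=O
Why: N-acyliminium Pictet–Spengler cyclization, in which the two positions ortho to the side chain are equivalent and each is para to one methoxy and ortho to the other, while the benzyl carbamate tolerates TFA.

Step 5
Reactants: 8 benzyl (S)-6,8-dimethoxy-3-methyl-3,4-dihydroisoquinoline-2(1H)-carboxylate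
Product: 9 benzyl (S)-5-iodo-6,8-dimethoxy-3-methyl-3,4-dihydroisoquinoline-2(1H)-carboxylate
Conditions: NIS (1 equiv), TFA (cat.), MeCN, 0 °C, dark
Reagents that add atoms: N-iodosuccinimide, O=C1CCC(=O)N1I
Why: Electrophilic aromatic iodination should prefer C5, which is para to the C8 methoxy and ortho to the C6 methoxy, over C7, which is squeezed between two methoxy groups, as is usual for 3,5-dimethoxytoluene-type rings.

Step 6
Reactants: 9 benzyl (S)-5-iodo-6,8-dimethoxy-3-methyl-3,4-dihydroisoquinoline-2(1H)-carboxylate; 10 trimethylsilylacetylene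
Product: 12 benzyl (S)-5-ethynyl-6,8-dimethoxy-3-methyl-3,4-dihydroisoquinoline-2(1H)-carboxylate, via silyl alkyne 11 (not isolated)
Conditions: PdCl2(PPh3)2, CuI, Et3N, THF, 60 °C; filter, concentrate; then K2CO3 (cat.), MeOH, rt
Reagents that add atoms: none
Why: Sonogashira coupling forms the future biaryl bond C5–C1' as an unhindered aryl–alkyne bond, and base-catalysed methanolysis then removes the silyl group without touching the carbamate.

Step 7
Reactants: 13 2-bromo-5-methylanisole; 10 trimethylsilylacetylene
Product: 15 2-ethynyl-5-methylanisole, via silyl alkyne 14 (not isolated)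
Conditions: PdCl2(PPh3)2, CuI, Et3N, 80 °C, sealed tube; filter, concentrate; then K2CO3 (cat.), MeOH, rt
Reagents that add atoms: none
Why: Sonogashira coupling of the aryl bromide (C4'–C4a') followed by protodesilylation, both routine on anisole substrates.

Step 8
Reactants: 15 2-ethynyl-5-methylanisole
Product: 16 (E)-2-iodo-1-(2-methoxy-4-methylphenyl)ethenyl acetate (aryl cis to iodine)
Conditions: NIS (1 equiv), AcOH–CH2Cl2, 0 °C to rt, dark, no silver salt, no base
Reagents that add atoms: N-iodosuccinimide, O=C1CCC(=O)N1I; acetic acid, CC(=O)O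
Why: Electrophilic anti iodoacyloxylation of an aryl alkyne puts iodine on the terminal carbon and acetate on the cation-stabilizing benzylic carbon from the side away from iodine, so aryl and iodine end up cis (E, since oxygen outranks aryl carbon), and leaving out silver and base avoids the iodoalkyne path that would give the other isomer.

Step 9
Reactants: 12 benzyl (S)-5-ethynyl-6,8-dimethoxy-3-methyl-3,4-dihydroisoquinoline-2(1H)-carboxylate; 16 (E)-2-iodo-1-(2-methoxy-4-methylphenyl)ethenyl acetate
Product: 17 benzyl (S)-5-[(E)-4-acetoxy-4-(2-methoxy-4-methylphenyl)but-3-en-1-yn-1-yl]-6,8-dimethoxy-3-methyl-3,4-dihydroisoquinoline-2(1H)-carboxylate (anisole ring cis to the alkynyl group)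
Conditions: PdCl2(PPh3)2, CuI, Et3N, THF, rt, degassed
Reagents that add atoms: none
Why: Sonogashira coupling of a vinyl iodide (C2'–C3') runs at room temperature with retention of alkene geometry, and a tertiary amine base does not cleave the enol acetate.

Step 10
Reactants: 17 benzyl (S)-5-[(E)-4-acetoxy-4-(2-methoxy-4-methylphenyl)but-3-en-1-yn-1-yl]-6,8-dimethoxy-3-methyl-3,4-dihydroisoquinoline-2(1H)-carboxylate
Product: 18 benzyl (S)-5-(4-acetoxy-5-methoxy-7-methylnaphthalen-1-yl)-6,8-dimethoxy-3-methyl-3,4-dihydroisoquinoline-2(1H)-carboxylate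
Conditions: PtCl2 (10 mol %), CO (1 atm), toluene, 80 °C
Reagents that add atoms: none
Why: PtCl2, made more electrophilic by CO, binds the in-plane π bond of the alkyne and slips toward C2', because the 2,4-dimethoxyaryl group on C1', turned perpendicular to the enyne plane as in the product, carries the developing positive charge; C8a' attacks C1' anti to platinum, the arenium ion loses its proton, and protodemetalation of the C2'–Pt bond releases 18 and divalent platinum. The closest known reaction type is the PtCl2- or gold-catalysed intramolecular hydroarylation (cycloisomerization) of 1-aryl-1-en-3-ynes and 2-alkynylbiaryls to naphthalenes and phenanthrenes. The single ring closed, C1'–C2'–C3'–C4'–C4a'–C8a', forms in the 6-endo-dig mode through the new C1'–C8a' bond. No stereocentre is created and C3 is a spectator; the new C5–C1' axis arises without control. The step needs carbon attack rather than oxygen attack, 6-endo rather than 5-exo closure, and a single site on the anisole ring. The E geometry holds the enol oxygen and its acetyl group trans to the alkyne, the acetyl group weakens the vinylogous donation toward C1' (which involves only the out-of-plane π bond) so that the aryl group on C1' decides the polarization, the nearby methoxy oxygens can add only reversibly because a methyloxonium ion has no easy exit, and C5' is blocked so that C8a' is the only ortho carbon available.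

Step 11
Reactants: 18 benzyl (S)-5-(4-acetoxy-5-methoxy-7-methylnaphthalen-1-yl)-6,8-dimethoxy-3-methyl-3,4-dihydroisoquinoline-2(1H)-carboxylate
Product: 20 benzyl (S)-5-(4,5-dimethoxy-7-methylnaphthalen-1-yl)-6,8-dimethoxy-3-methyl-3,4-dihydroisoquinoline-2(1H)-carboxylate, via naphthol 19 (not isolated)
Conditions: K2CO3, MeOH, rt, argon; then MeI, DMF, rt
Reagents that add atoms: methyl iodide, CI
Why: Base-mediated methanolysis of the aryl acetate and Williamson O-methylation of the resulting naphtholate in the same flask, under which the carbamate and the aryl ethers are inert.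

Step 12
Reactants: 20 benzyl (S)-5-(4,5-dimethoxy-7-methylnaphthalen-1-yl)-6,8-dimethoxy-3-methyl-3,4-dihydroisoquinoline-2(1H)-carboxylate
Product: 21 (S)-5-(4,5-dimethoxy-7-methylnaphthalen-1-yl)-6,8-dimethoxy-3-methyl-1,2,3,4-tetrahydroisoquinoline (target)
Conditions: H2 (1 atm), 10% Pd/C, EtOH, rt
Reagents that add atoms: none
Why: Hydrogenolysis of the benzyl carbamate with loss of CO2 frees the secondary amine under conditions that leave the naphthalene, the aryl ethers and C3 unchanged.

Compound list
1 | L-alaninol, (S)-2-aminopropan-1-ol | C[C@H](N)CO | starting material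
2 | benzyl (S)-(1-hydroxypropan-2-yl)carbamate | C[C@H](NC(=O)OCc1ccccc1)CO | intermediate
3 | (S)-2-(benzyloxycarbonylamino)propyl 4-methylbenzenesulfonate | C[C@H](NC(=O)OCc1ccccc1)COS(=O)(=O)c1ccc(C)cc1 | intermediate
4 | benzyl (S)-2-methylaziridine-1-carboxylate | C[C@H]1CN1C(=O)OCc2ccccc2 | intermediate
5 | 1-bromo-3,5-dimethoxybenzene | COc1cc(Br)cc(OC)c1 | starting material
6 | 3,5-dimethoxyphenylmagnesium bromide | COc1cc([Mg]Br)cc(OC)c1 | intermediate
7 | benzyl (S)-[1-(3,5-dimethoxyphenyl)propan-2-yl]carbamate | C[C@H](NC(=O)OCc1ccccc1)Cc1cc(OC)cc(OC)c1 | intermediate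
8 | benzyl (S)-6,8-dimethoxy-3-methyl-3,4-dihydroisoquinoline-2(1H)-carboxylate | COc1cc(OC)c2c(c1)C[C@H](C)N(C(=O)OCc3ccccc3)C2 | intermediate
9 | benzyl (S)-5-iodo-6,8-dimethoxy-3-methyl-3,4-dihydroisoquinoline-2(1H)-carboxylate | COc1cc(OC)c2c(c1I)C[C@H](C)N(C(=O)OCc3ccccc3)C2 | intermediate
10 | trimethylsilylacetylene | C#C[Si](C)(C)C | starting material
11 | benzyl (S)-6,8-dimethoxy-3-methyl-5-[(trimethylsilyl)ethynyl]-3,4-dihydroisoquinoline-2(1H)-carboxylate | COc1cc(OC)c2c(c1C#C[Si](C)(C)C)C[C@H](C)N(C(=O)OCc3ccccc3)C2 | intermediate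
12 | benzyl (S)-5-ethynyl-6,8-dimethoxy-3-methyl-3,4-dihydroisoquinoline-2(1H)-carboxylate | COc1cc(OC)c2c(c1C#C)C[C@H](C)N(C(=O)OCc3ccccc3)C2 | intermediate
13 | 2-bromo-5-methylanisole | COc1cc(C)ccc1Br | starting material
14 | [(2-methoxy-4-methylphenyl)ethynyl]trimethylsilane | COc1cc(C)ccc1C#C[Si](C)(C)C | intermediate
15 | 2-ethynyl-5-methylanisole | COc1cc(C)ccc1C#C | intermediate
16 | (E)-2-iodo-1-(2-methoxy-4-methylphenyl)ethenyl acetate | COc1cc(C)ccc1/C(OC(C)=O)=C\I | intermediate
17 | benzyl (S)-5-[(E)-4-acetoxy-4-(2-methoxy-4-methylphenyl)but-3-en-1-yn-1-yl]-6,8-dimethoxy-3-methyl-3,4-dihydroisoquinoline-2(1H)-carboxylate | COc1cc(C)ccc1/C(OC(C)=O)=C\C#Cc1c(OC)cc(OC)c2c1C[C@H](C)N(C(=O)OCc3ccccc3)C2 | intermediate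
18 | benzyl (S)-5-(4-acetoxy-5-methoxy-7-methylnaphthalen-1-yl)-6,8-dimethoxy-3-methyl-3,4-dihydroisoquinoline-2(1H)-carboxylate | CC(=O)Oc1ccc(-c2c(OC)cc(OC)c3c2C[C@H](C)N(C(=O)OCc4ccccc4)C3)c2cc(C)cc(OC)c12 | intermediate
19 | benzyl (S)-5-(4-hydroxy-5-methoxy-7-methylnaphthalen-1-yl)-6,8-dimethoxy-3-methyl-3,4-dihydroisoquinoline-2(1H)-carboxylate | Oc1ccc(-c2c(OC)cc(OC)c3c2C[C@H](C)N(C(=O)OCc4ccccc4)C3)c2cc(C)cc(OC)c12 | intermediate
20 | benzyl (S)-5-(4,5-dimethoxy-7-methylnaphthalen-1-yl)-6,8-dimethoxy-3-methyl-3,4-dihydroisoquinoline-2(1H)-carboxylate | COc1ccc(-c2c(OC)cc(OC)c3c2C[C@H](C)N(C(=O)OCc4ccccc4)C3)c2cc(C)cc(OC)c12 | intermediate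
21 | (S)-5-(4,5-dimethoxy-7-methylnaphthalen-1-yl)-6,8-dimethoxy-3-methyl-1,2,3,4-tetrahydroisoquinoline | COc1cc(OC)c(-c2ccc(OC)c3c(OC)cc(C)cc23)c2c1CN[C@@H](C)C2 | target

Total step count: 12. Longest linear sequence: 10 (steps 1–6 and 9–12).

Steps most likely to fail

Step 10. C8a' lies meta to both donor groups of its ring, so its attack on C1' may be too slow. Closure in the 5-exo mode at C2', demethylative attack by a neighbouring methoxy oxygen, or oligomerization of the enyne could then take over. The fallback gives up the ring closure and forms C5–C1' by a Suzuki–Miyaura coupling; it sets out from 13 and 9 and comes back at 20. LDA-induced loss of HBr from 13 in THF in the presence of 2-methoxyfuran (aryne Diels–Alder reaction) should give 1,8-dimethoxy-6-methyl-1,4-dihydro-1,4-epoxynaphthalene F1. In this cycloaddition the nucleophilic C5 of the furan bonds to the aryne carbon remote from methoxy. A trace of acid opens the ketal bridge to 4,5-dimethoxy-7-methylnaphthalen-1-ol F2. Tf2O and pyridine convert it into 4,5-dimethoxy-7-methylnaphthalen-1-yl trifluoromethanesulfonate F3. Miyaura borylation (B2pin2, PdCl2(dppf), KOAc, dioxane, 80 °C) gives the naphthyl pinacol boronate F4. Coupling of this boronate with 9 (Pd(OAc)2, SPhos, K3PO4, toluene–water, 100 °C) gives 20.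

Step 8. The cation next to the o-methoxyaryl group is open rather than bridged, so acetate may also enter syn to iodine and erode the geometry. Iodination of the ring para to methoxy and a second iodination of the enol acetate are further drains. The fallback builds the alkene by syn-carbometalation instead; it sets out from 13 and 12 and comes back at 20. Double elimination of chloroacetaldehyde dimethyl acetal (NaNH2, liquid NH3, then aqueous quench) gives methoxyacetylene F5. Compound 13 is converted with Mg in THF into (2-methoxy-4-methylphenyl)magnesium bromide F6 and with CuBr·SMe2 into (2-methoxy-4-methylphenyl)copper F7. Syn-carbocupration of the alkyne, with aryl going to the oxygen-bearing carbon, gives the β-methoxyvinylcopper F8. It is kept below −20 °C to prevent β-elimination of methoxide and is quenched with I2 to 1-[(E)-2-iodo-1-methoxyethenyl]-2-methoxy-4-methylbenzene F9 (aryl cis to iodine). Sonogashira coupling with 12 under the conditions of step 9 gives the (E)-methyl enol ether enyne F10. Its closure with PtCl2 as in step 10 gives 20 directly, with the C4' methoxy already in place.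

Step 3. The Grignard reagent may add to the carbamate carbonyl, or bromide may open the aziridine faster than aryl is transferred from copper. The fallback reverses the polarity of the C4–C4a bond formation; it sets out from 2 and 5 and comes back at 7, bypassing steps 2 and 3. Appel iodination of 2 (I2, PPh3, imidazole, CH2Cl2) gives benzyl (S)-(1-iodopropan-2-yl)carbamate F11. Zinc insertion (Zn dust, cat. I2, DMF, rt) gives the β-amidoalkylzinc iodide F12. Negishi coupling with 5 (Pd2(dba)3, SPhos, DMF, rt to 50 °C) gives 7 without touching the stereocentre.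

Further compounds
F1 | step 10 | 1,8-dimethoxy-6-methyl-1,4-dihydro-1,4-epoxynaphthalene (racemic) | COc1cc(C)cc2c1C1(OC)C=CC2O1
F2 | step 10 | 4,5-dimethoxy-7-methylnaphthalen-1-ol | COc1ccc(O)c2cc(C)cc(OC)c12
F3 | step 10 | 4,5-dimethoxy-7-methylnaphthalen-1-yl trifluoromethanesulfonate | COc1ccc(OS(=O)(=O)C(F)(F)F)c2cc(C)cc(OC)c12
F4 | step 10 | 2-(4,5-dimethoxy-7-methylnaphthalen-1-yl)-4,4,5,5-tetramethyl-1,3,2-dioxaborolane | COc1ccc(B3OC(C)(C)C(C)(C)O3)c2cc(C)cc(OC)c12
F5 | step 8 | methoxyacetylene | COC#C
F6 | step 8 | (2-methoxy-4-methylphenyl)magnesium bromide | COc1cc(C)ccc1[Mg]Br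
F7 | step 8 | (2-methoxy-4-methylphenyl)copper | COc1cc(C)ccc1[Cu]
F8 | step 8 | [(E)-2-methoxy-2-(2-methoxy-4-methylphenyl)ethenyl]copper (aryl cis to copper) | COc1cc(C)ccc1/C(OC)=C\[Cu]
F9 | step 8 | 1-[(E)-2-iodo-1-methoxyethenyl]-2-methoxy-4-methylbenzene | COc1cc(C)ccc1/C(OC)=C\I
F10 | step 8 | benzyl (S)-6,8-dimethoxy-5-[(E)-4-methoxy-4-(2-methoxy-4-methylphenyl)but-3-en-1-yn-1-yl]-3-methyl-3,4-dihydroisoquinoline-2(1H)-carboxylate | COc1cc(C)ccc1/C(OC)=C\C#Cc1c(OC)cc(OC)c2c1C[C@H](C)N(C(=O)OCc3ccccc3)C2
F11 | step 3 | benzyl (S)-(1-iodopropan-2-yl)carbamate | C[C@H](NC(=O)OCc1ccccc1)CI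
F12 | step 3 | [(S)-2-(benzyloxycarbonylamino)propyl]zinc iodide | C[C@H](NC(=O)OCc1ccccc1)C[Zn]I
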